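**Retrosynthetic overview**
1. Target ⇐ enone ester 25 (reagent-controlled ketone reduction sets C7) ⇐ β-keto ester 22 ⇐ spiro ketone 18 (C8 carboxylation, then dehydrogenation).
2. Side chain: C1'–C2' bond by a radical reductive olefin–enone coupling of a C1-vinyl group with isopropyl vinyl ketone; the vinyl group comes from radical vinylation of the C1 alcohol.
3. Spiro centre C5 and the cyclopentanone ⇐ vinylogous semipinacol ring expansion (cyclobutanol → cyclopentanone) of the adduct of lithiated 3-bromocyclohexenone ketal and (S)-2-methylcyclobutanone.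
4. (S)-2-Methylcyclobutanone ⇐ cyclopropylcarbinyl → cyclobutanone ring expansion of the Kulinkovich product of ethyl (S)-lactate.
5. Ring order: the six-membered ring is bought; cyclopropane → cyclobutane → cyclopentane by two consecutive 1,2-shifts, the second one closing the spiro junction.

Assumption: locants follow the spiro[4.5]decane core of the target (C1 side chain, C4 methyl, C5 spiro, C7 OH, C8 CO2Me; side chain C1'–C4'). The carbinol epimers of 9 and 12 are drawn as the expected major isomers; both converge.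

**Step 1**
Reactants: 1 ethyl (S)-lactate; 2 ethylmagnesium bromide
Product: 3 1-[(1S)-1-hydroxyethyl]cyclopropan-1-ol
Conditions: EtMgBr (3.5 equiv), Ti(OiPr)4 (20 mol%), THF/Et2O, 0 °C → rt; then H2O
Reagents that add atoms: none
Why: Kulinkovich cyclopropanation of the ester (the free OH is carried as its magnesium alkoxide); the lactate stereocentre is not touched.

**Step 2**
Reactants: 3 1-[(1S)-1-hydroxyethyl]cyclopropan-1-ol
Product: 5 (2S)-2-methylcyclobutan-1-one, via secondary mesylate 4 (not isolated)
Conditions: MsCl, Et3N, CH2Cl2, −10 °C → rt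
Reagents that add atoms: none
Why: Pinacol-type cyclopropylcarbinyl → cyclobutanone ring expansion; a ring CH2 migrates anti to the departing mesylate with the cyclopropanol oxygen pushing, so the carbinol carbon is inverted stereospecifically and becomes (S)-C2.

**Step 3**
Reactants: 6 3-bromocyclohex-2-en-1-one
Product: 7 7-bromo-1,4-dioxaspiro[4.5]dec-6-ene
Conditions: (TMSOCH2)2, TMSOTf (2 mol%), CH2Cl2, −78 °C
Reagents that add atoms: 1,2-bis(trimethylsilyloxy)ethane, C[Si](C)(C)OCCO[Si](C)(C)C
Why: Noyori ketalisation at low temperature protects the ketone without moving the C=C bond out of conjugation with the ketal carbon.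

**Step 4**
Reactants: 7 7-bromo-1,4-dioxaspiro[4.5]dec-6-ene; 5 (2S)-2-methylcyclobutan-1-one
Product: 9 (1R,2S)-1-(1,4-dioxaspiro[4.5]dec-6-en-7-yl)-2-methylcyclobutan-1-ol, via vinyllithium 8 (not isolated)
Conditions: t-BuLi (2 equiv), THF, −78 °C; then 5, −78 °C; then H2O
Reagents that add atoms: none
Why: Br/Li exchange and 1,2-addition to the strained ketone (faster than enolisation, so C2 is not epimerised), anti to the methyl group; the new carbinol centre becomes sp2 in step 5, so its configuration is irrelevant.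

**Step 5**
Reactants: 9 (1R,2S)-1-(1,4-dioxaspiro[4.5]dec-6-en-7-yl)-2-methylcyclobutan-1-ol
Product: 11 (4S,5S)-4-methylspiro[4.5]decane-1,7-dione 7-(ethylene ketal), via hydroxyethyl enol ether 10 (not isolated)
Conditions: TRIP N-triflylphosphoramide (5 mol%, the antipode matched to 9), 4 Å MS, PhMe, −20 °C → rt
Reagents that add atoms: none
Why: Proposed new method: a chiral Brønsted acid opens the allylic ketal to a 2-hydroxyethoxy-allyl cation paired with the chiral anion (which also hydrogen-bonds the cyclobutanol OH); the more substituted cyclobutane carbon (CHMe, with retention → C4) migrates to the cationic C5 (vinylogous semipinacol ring expansion, cyclobutanol → cyclopentanone), and the enol ether 10 recloses to the dioxolane so the C7 carbonyl stays masked. C5 is set by the torsional preference for the migrating-carbon methyl to lie syn to the vinylic C6–H rather than C10H2, with the catalyst antipode chosen to reinforce it (matched antipode to be confirmed by experiment). Closest known reaction types are the amine-catalysed vinylogous α-ketol rearrangement of 3-(1-hydroxycyclobutyl)enones and chiral phosphoric acid-catalysed semipinacol expansions of oxocarbenium-substituted cyclobutanols.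

**Step 6**
Reactants: 11 (4S,5S)-4-methylspiro[4.5]decane-1,7-dione 7-(ethylene ketal)
Product: 12 (1R,4S,5S)-1-hydroxy-4-methylspiro[4.5]decan-7-one ethylene ketal
Conditions: NaBH4, MeOH, 0 °C → rt
Reagents that add atoms: none
Why: Hydride reduction of the only free ketone; the carbinol configuration does not matter because C1 becomes a radical in step 7.

**Step 7**
Reactants: 12 (1R,4S,5S)-1-hydroxy-4-methylspiro[4.5]decan-7-one ethylene ketal; 13 vinyl bromide
Product: 15 (1R,4S,5S)-1-ethenyl-4-methylspiro[4.5]decan-7-one ethylene ketal, via NHC-alcohol adduct 14 (not isolated)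
Conditions: 5,7-di-tert-butyl-3-phenylbenzoxazolium BF4, pyridine, MTBE, rt; then 13, [Ir(ppy)2(dtbbpy)]PF6 (1 mol%), NiBr2·dtbbpy (5 mol%), quinuclidine, DMA, blue LEDs, rt
Reagents that add atoms: none
Why: NHC-mediated deoxygenative Ni/photoredox C(sp3)–C(sp2) cross-coupling; the planar C1 radical is captured by nickel on the face anti to the C4 methyl and the axial ketal oxygen of the C6 arm, so the vinyl group ends trans to the methyl (moderate to good dr expected, minor epimer separable).

**Step 8**
Reactants: 15 (1R,4S,5S)-1-ethenyl-4-methylspiro[4.5]decan-7-one ethylene ketal; 16 4-methylpent-1-en-3-one (isopropyl vinyl ketone)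
Product: 18 (1R,4S,5S)-4-methyl-1-[(2R)-6-methyl-5-oxoheptan-2-yl]spiro[4.5]decan-7-one, via side-chain ketal 17 (not isolated)
Conditions: 16 (3 equiv), Fe(acac)3 (30 mol%), PhSiH3, EtOH/(CH2OH)2, 60 °C; then 2 M HCl, THF, rt
Reagents that add atoms: water, O
Why: MHAT-initiated reductive olefin–enone coupling (Giese addition): H• adds to the terminal CH2, and the secondary C1' radical, in the A1,3-minimised conformer (C1–H eclipsing the radical's CH3), adds to the enone anti to the quaternary C5, which gives (1'R); aqueous acid then removes the dioxolane.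

**Step 9**
Reactants: 18 (1R,4S,5S)-4-methyl-1-[(2R)-6-methyl-5-oxoheptan-2-yl]spiro[4.5]decan-7-one; 19 methyl chloroformate
Product: 22 methyl (1R,4S,5S)-4-methyl-1-[(2R)-6-methyl-5-oxoheptan-2-yl]-7-oxospiro[4.5]decane-8-carboxylate, via pyrrolidine enamine 20 (not isolated), via C-acylated enamine 21 (not isolated)
Conditions: pyrrolidine, TsOH (cat.), PhH, reflux (−H2O); then 19, i-Pr2NEt, MeCN, 0 °C → rt; then AcOH/H2O
Reagents that add atoms: water, O
Why: Stork enamine acylation; pyrrolidine condenses only with the unhindered cyclohexanone (not the α-branched acyclic ketone), and C-acylation takes place at C8 rather than at the neopentyl C6 (Curtin–Hammett over the two enamine regioisomers).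

**Step 10**
Reactants: 22 methyl (1R,4S,5S)-4-methyl-1-[(2R)-6-methyl-5-oxoheptan-2-yl]-7-oxospiro[4.5]decane-8-carboxylate
Product: 25 methyl (1R,4S,5S)-4-methyl-1-[(2R)-6-methyl-5-oxoheptan-2-yl]-7-oxospiro[4.5]dec-8-ene-8-carboxylate, via α-phenylselenide 23 (not isolated), via selenoxide 24 (not isolated)
Conditions: PhSeCl, pyridine, CH2Cl2, 0 °C; then 30% H2O2, 0 °C → rt
Reagents that add atoms: none
Why: Selenenylation of the β-keto ester (the simple ketone does not react under pyridine conditions) and selenoxide syn-elimination, which can only go towards C9.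

**Step 11**
Reactants: 25 methyl (1R,4S,5S)-4-methyl-1-[(2R)-6-methyl-5-oxoheptan-2-yl]-7-oxospiro[4.5]dec-8-ene-8-carboxylate
Product: 26 methyl (1R,4S,5S,7S)-7-hydroxy-4-methyl-1-[(2R)-6-methyl-5-oxoheptan-2-yl]spiro[4.5]dec-8-ene-8-carboxylate
Conditions: (R)-Me-CBS (20 mol%), catecholborane (1.2 equiv), PhMe, −78 °C; then MeOH, aq. NaOH
Reagents that add atoms: none
Why: Corey–Bakshi–Shibata reduction; the α-carbomethoxy-vinyl side acts as the large group, so the (R)-catalyst delivers hydride to give the (7S)-allylic alcohol by reagent control, and limiting borane at −78 °C is expected to spare the hindered isopropyl ketone and the ester.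

**Compound list**
1 | ethyl (S)-lactate | C[C@H](O)C(=O)OCC | starting material
2 | ethylmagnesium bromide | CC[Mg]Br | starting material
3 | 1-[(1S)-1-hydroxyethyl]cyclopropan-1-ol | C[C@H](O)C1(O)CC1 | intermediate
4 | (1S)-1-(1-hydroxycyclopropyl)ethyl methanesulfonate | C[C@H](OS(C)(=O)=O)C1(O)CC1 | intermediate
5 | (2S)-2-methylcyclobutan-1-one | C[C@H]1CCC1=O | intermediate
6 | 3-bromocyclohex-2-en-1-one | O=C1C=C(Br)CCC1 | starting material
7 | 7-bromo-1,4-dioxaspiro[4.5]dec-6-ene | BrC1=CC2(CCC1)OCCO2 | intermediate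
8 | 1,4-dioxaspiro[4.5]dec-6-en-7-yllithium | [Li]C1=CC2(CCC1)OCCO2 | intermediate
9 | (1R,2S)-1-(1,4-dioxaspiro[4.5]dec-6-en-7-yl)-2-methylcyclobutan-1-ol | C[C@H]1CC[C@]1(O)C2=CC3(CCC2)OCCO3 | intermediate
10 | 7-(2-hydroxyethoxy)-4-methylspiro[4.5]dec-6-en-1-one (C4 and C5 as in 11) | O=C1CC[C@H](C)[C@]12C=C(OCCO)CCC2 | intermediate
11 | (4S,5S)-4-methylspiro[4.5]decane-1,7-dione 7-(ethylene ketal) | O=C1CC[C@H](C)[C@]12CC3(OCCO3)CCC2 | intermediate
12 | (1R,4S,5S)-1-hydroxy-4-methylspiro[4.5]decan-7-one ethylene ketal | O[C@@H]1CC[C@H](C)[C@]12CC3(OCCO3)CCC2 | intermediate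
13 | vinyl bromide | C=CBr | starting material
14 | 2-alkoxy-5,7-di-tert-butyl-3-phenyl-2,3-dihydro-1,3-benzoxazole adduct of 12 | CC(C)(C)c1cc2N(c3ccccc3)C(O[C@@H]4CC[C@H](C)[C@]45CC6(OCCO6)CCC5)Oc2c(c1)C(C)(C)C | intermediate
15 | (1R,4S,5S)-1-ethenyl-4-methylspiro[4.5]decan-7-one ethylene ketal | C=C[C@H]1CC[C@H](C)[C@]12CC3(OCCO3)CCC2 | intermediate
16 | 4-methylpent-1-en-3-one (isopropyl vinyl ketone) | CC(C)C(=O)C=C | starting material
17 | (1R,4S,5S)-4-methyl-1-[(2R)-6-methyl-5-oxoheptan-2-yl]spiro[4.5]decan-7-one ethylene ketal | CC(C)C(=O)CC[C@@H](C)[C@H]1CC[C@H](C)[C@]12CC3(OCCO3)CCC2 | intermediate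
18 | (1R,4S,5S)-4-methyl-1-[(2R)-6-methyl-5-oxoheptan-2-yl]spiro[4.5]decan-7-one | CC(C)C(=O)CC[C@@H](C)[C@H]1CC[C@H](C)[C@]12CC(=O)CCC2 | intermediate
19 | methyl chloroformate | COC(Cl)=O | starting material
20 | 7-(pyrrolidin-1-yl)spiro[4.5]dec-7-ene enamine of 18 | CC(C)C(=O)CC[C@@H](C)[C@H]1CC[C@H](C)[C@]12CC(N3CCCC3)=CCC2 | intermediate
21 | methyl 7-(pyrrolidin-1-yl)spiro[4.5]dec-7-ene-8-carboxylate derivative of 18 | CC(C)C(=O)CC[C@@H](C)[C@H]1CC[C@H](C)[C@]12CC(N3CCCC3)=C(C(=O)OC)CC2 | intermediate
22 | methyl (1R,4S,5S)-4-methyl-1-[(2R)-6-methyl-5-oxoheptan-2-yl]-7-oxospiro[4.5]decane-8-carboxylate (C8 epimers/enol) | CC(C)C(=O)CC[C@@H](C)[C@H]1CC[C@H](C)[C@]12CC(=O)C(C(=O)OC)CC2 | intermediate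
23 | 8-(phenylselanyl) derivative of 22 | CC(C)C(=O)CC[C@@H](C)[C@H]1CC[C@H](C)[C@]12CC(=O)C([Se]c3ccccc3)(C(=O)OC)CC2 | intermediate
24 | selenoxide of 23 | CC(C)C(=O)CC[C@@H](C)[C@H]1CC[C@H](C)[C@]12CC(=O)C([Se](=O)c3ccccc3)(C(=O)OC)CC2 | intermediate
25 | methyl (1R,4S,5S)-4-methyl-1-[(2R)-6-methyl-5-oxoheptan-2-yl]-7-oxospiro[4.5]dec-8-ene-8-carboxylate | CC(C)C(=O)CC[C@@H](C)[C@H]1CC[C@H](C)[C@]12CC(=O)C(C(=O)OC)=CC2 | intermediate
26 | methyl (1R,4S,5S,7S)-7-hydroxy-4-methyl-1-[(2R)-6-methyl-5-oxoheptan-2-yl]spiro[4.5]dec-8-ene-8-carboxylate | COC(=O)C1=CC[C@@]2(C[C@@H]1O)[C@@H]([C@H](C)CCC(=O)C(C)C)CC[C@@H]2C | target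

**Step count and risks**
Total steps: 11. Longest linear sequence: 10 (steps 1, 2, 4–11; step 3 is the side branch).

Three steps most likely to fail:

Step 5 (the proposed new ring expansion). The acid may ionise the tertiary allylic cyclobutanol instead of the ketal, the unsubstituted CH2 may migrate, or the C5 selectivity may be low. The fallback uses known chemistry and sets out from 9. Mild hydrolysis (PPTS, acetone/H2O) gives 3-[(1R,2S)-1-hydroxy-2-methylcyclobutyl]cyclohex-2-en-1-one F1. The established amine-catalysed vinylogous α-ketol rearrangement (9-amino-9-deoxy-epi-cinchona amine with N-Boc-phenylglycine, iminium activation) then gives (4S,5S)-4-methylspiro[4.5]decane-1,7-dione F2. Chemoselective ketalisation of the unhindered cyclohexanone (ethylene glycol, PPTS, PhH, −H2O; the α-quaternary cyclopentanone is much slower) comes back to the route at 11.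

Step 7 (deoxygenative vinylation). Adduct formation at the neopentyl-type secondary alcohol may be slow, and the facial selectivity rests on the 1,3-methyl group and the ketal. The fallback is polar and sets out from 11, bypassing 12. Wittig methoxymethylenation (Ph3P=CHOMe) gives the enol ether (4S,5S)-1-(methoxymethylidene)-4-methylspiro[4.5]decan-7-one ethylene ketal F3. Dilute acid (0.1 M HCl, THF, 0 °C; enol ether cleaved, dioxolane kept) and base equilibration (K2CO3, MeOH) give the aldehyde (1S,4S,5S)-1-formyl-4-methylspiro[4.5]decan-7-one ethylene ketal F4, with the formyl group expected to settle anti to the C4 methyl and the ketal-bearing arm (ratio to be checked). Salt-free methylenation (Ph3P=CH2, −78 → 0 °C) comes back at 15.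

Step 8 (C1' set by acyclic 1,2-induction in the radical addition). The dr may be modest and some alkene may simply be reduced. The fallback puts C1' under catalyst control and sets out from 12. The kinetic lithium enolate of 3-methylbutan-2-one is alkylated with 2,3-dibromopropene to give 6-bromo-2-methylhept-6-en-3-one F5. This is coupled with 12 under the step 7 conditions to give the 1,1-disubstituted alkene (1R,4S,5S)-4-methyl-1-(6-methyl-5-oxohept-1-en-2-yl)spiro[4.5]decan-7-one ethylene ketal F6. Iridium-catalysed asymmetric hydrogenation with a chiral P,N-ligand (H2, CH2Cl2) then comes back at 17, which is hydrolysed to 18 as in step 8.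

**Further compounds**
F1 | step 5 | 3-[(1R,2S)-1-hydroxy-2-methylcyclobutyl]cyclohex-2-en-1-one | C[C@H]1CC[C@]1(O)C2=CC(=O)CCC2
F2 | step 5 | (4S,5S)-4-methylspiro[4.5]decane-1,7-dione | O=C1CC[C@H](C)[C@]12CC(=O)CCC2
F3 | step 7 | (4S,5S)-1-(methoxymethylidene)-4-methylspiro[4.5]decan-7-one ethylene ketal | COC=C1CC[C@H](C)[C@]12CC3(OCCO3)CCC2
F4 | step 7 | (1S,4S,5S)-1-formyl-4-methylspiro[4.5]decan-7-one ethylene ketal | O=C[C@H]1CC[C@H](C)[C@]12CC3(OCCO3)CCC2
F5 | step 8 | 6-bromo-2-methylhept-6-en-3-one | CC(C)C(=O)CCC(Br)=C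
F6 | step 8 | (1R,4S,5S)-4-methyl-1-(6-methyl-5-oxohept-1-en-2-yl)spiro[4.5]decan-7-one ethylene ketal | CC(C)C(=O)CCC(=C)[C@H]1CC[C@H](C)[C@]12CC3(OCCO3)CCC2
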